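**Strategy.** Everything rests on cutting the C1–C2 bond of ring B. The step exploits that C1 carries two aryl groups, with the C6 methoxy group of ring A and the C4′ oxygen of the pendant guaiacyl ring both para to it: a hydroxyl on C1 leaves as water under mild acid, and the adjacent C2, as α-carbon of an aldehyde whose carbonyl becomes the acyloxymethyl arm, is the nucleophile. One aminocatalytic operation funnels both carbinol epimers through a single cation, closes ring B, sets C1 and C2 against the preformed (R)-C3 centre and leaves the two oxygenated arms differentiated. The precursor is an open-chain (R)-3-(silyloxymethyl)-4-arylbutanal with the diaryl carbinol ortho to the chain.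

Key step: step 11

Locants: tetralin numbering is used throughout, also for open-chain compounds (C1 bears the pendant aryl ring, C2 the coumaroyloxymethyl arm, C3 the hydroxymethyl arm, C4 is the benzylic CH2; ring A is the fused benzene ring C4a–C8a with OMe on C6 and OH on C7; ring B is the carbocycle). TBS = tert-butyldimethylsilyl, TBDPS = tert-butyldiphenylsilyl.

Assumption: 6-bromovanillin is taken as a catalogue compound, because direct bromination of vanillin gives the 5-bromo isomer and the Br must sit para to the methoxy group.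

Step 1
Reactants: 1 6-bromovanillin (2-bromo-4-hydroxy-5-methoxybenzaldehyde)
Product: 2 2-bromo-4-(tert-butyldimethylsilyloxy)-5-methoxybenzaldehyde
Conditions: TBSCl (1.2 equiv), imidazole (2.5 equiv), DMF, 0 °C to rt
Reagents that add atoms: TBSCl, CC(C)(C)[Si](C)(C)Cl
Why: Imidazole-promoted O-silylation of the phenol masks the acidic OH before the hydride, enolate and organolithium steps.

Step 2
Reactants: 2 2-bromo-4-(TBS-oxy)-5-methoxybenzaldehyde
Product: 3 [2-bromo-4-(TBS-oxy)-5-methoxyphenyl]methanol
Conditions: NaBH4 (1.0 equiv), THF/MeOH (4:1), 0 °C, 20 min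
Reagents that add atoms: none
Why: Chemoselective borohydride reduction of the aryl aldehyde, run cold and briefly so that the aryl silyl ether para to the carbonyl group is not methanolysed.

Step 3
Reactants: 3 [2-bromo-4-(TBS-oxy)-5-methoxyphenyl]methanol
Product: 4 2-bromo-4-(TBS-oxy)-5-methoxybenzyl bromide
Conditions: CBr4 (1.2 equiv), PPh3 (1.2 equiv), CH2Cl2, 0 °C; used promptly
Reagents that add atoms: CBr4, BrC(Br)(Br)Br
Why: The Appel reaction converts the benzylic alcohol into the bromide under neutral conditions that leave the aryl silyl ether and the aryl bromide untouched.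

Step 4
Reactants: 5 (R)-4-benzyloxazolidin-2-one, 6 pent-4-enoyl chloride
Product: 8 (R)-4-benzyl-3-(pent-4-enoyl)oxazolidin-2-one, via lithium oxazolidinide 7 (not isolated)
Conditions: n-BuLi (1.05 equiv), THF, −78 °C; then 6 (1.1 equiv), −78 to 0 °C
Reagents that add atoms: none
Why: N-Acylation of the lithiated oxazolidinone installs the auxiliary, and the R antipode is required because the benzylic electrophile of step 5 must enter on the face that ends as the (R)-C3 centre of the target (the S auxiliary would give the enantiomeric series).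

Step 5
Reactants: 8 (R)-4-benzyl-3-(pent-4-enoyl)oxazolidin-2-one, 4 2-bromo-4-(TBS-oxy)-5-methoxybenzyl bromide
Product: 10 (R)-4-benzyl-3-[(2S)-2-[[2-bromo-4-(TBS-oxy)-5-methoxyphenyl]methyl]pent-4-enoyl]oxazolidin-2-one, via sodium Z-enolate 9 (not isolated)
Conditions: NaN(SiMe3)2 (1.1 equiv), THF, −78 °C; then 4 (1.2 equiv), −78 to −40 °C
Reagents that add atoms: none
Why: Evans asymmetric alkylation, in which the chelated sodium Z-enolate is attacked by the benzylic bromide on the face opposite the C4 benzyl group of the auxiliary, sets the future C3 stereocentre (descriptor S here, R once the allyl group has become the higher-ranked CH2CHO arm).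

Step 6
Reactants: 10 the alkylated imide
Product: 11 (2S)-2-[[2-bromo-4-(TBS-oxy)-5-methoxyphenyl]methyl]pent-4-en-1-ol
Conditions: LiBH4 (2 equiv), H2O (2 equiv), Et2O, 0 °C
Reagents that add atoms: none
Why: Reductive cleavage of the N-acyl oxazolidinone with LiBH4 gives the primary alcohol without touching the α-stereocentre, the aryl bromide or the alkene, and returns the auxiliary.

Step 7
Reactants: 11 (2S)-2-[[2-bromo-4-(TBS-oxy)-5-methoxyphenyl]methyl]pent-4-en-1-ol
Product: 12 tert-butyl-[(2S)-2-[[2-bromo-4-(TBS-oxy)-5-methoxyphenyl]methyl]pent-4-enoxy]diphenylsilane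
Conditions: TBDPSCl (1.2 equiv), imidazole (2.5 equiv), CH2Cl2, rt
Reagents that add atoms: TBDPSCl, CC(C)(C)[Si](Cl)(c1ccccc1)c1ccccc1
Why: Silylation of the primary alcohol as the bulky, acid-stable TBDPS ether ensures that this arm survives the acid of step 11, cannot form a lactol with the later aldehyde and sits equatorial in the cyclisation chair.

Step 8
Reactants: 13 vanillin
Product: 14 4-(tert-butyldimethylsilyloxy)-3-methoxybenzaldehyde
Conditions: TBSCl (1.2 equiv), imidazole (2.5 equiv), DMF, rt
Reagents that add atoms: TBSCl, CC(C)(C)[Si](C)(C)Cl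
Why: Routine phenol silylation gives the non-enolisable aldehyde partner with its OH masked against the aryllithium.

Step 9
Reactants: 12 the aryl bromide, 14 4-(TBS-oxy)-3-methoxybenzaldehyde
Product: 16 [4-(TBS-oxy)-3-methoxyphenyl]-[5-(TBS-oxy)-4-methoxy-2-[(2S)-2-[(TBDPS-oxy)methyl]pent-4-enyl]phenyl]methanol (both C1 epimers), via aryllithium 15 (not isolated)
Conditions: n-BuLi (1.1 equiv), THF, −78 °C, 20 min; then 14 (1.3 equiv), −78 to −40 °C; H2O quench
Reagents that add atoms: none
Why: Bromine–lithium exchange followed by 1,2-addition of the aryllithium to the aldehyde forms the C1–C8a bond and the doubly benzylic carbinol, whose uncontrolled C1 configuration is irrelevant because it is erased on ionisation in step 11.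

Step 10
Reactants: 16 the diaryl carbinol (both C1 epimers)
Product: 18 (3R)-4-[4-(TBS-oxy)-2-[hydroxy-[4-(TBS-oxy)-3-methoxyphenyl]methyl]-5-methoxyphenyl]-3-[(TBDPS-oxy)methyl]butanal (both C1 epimers), via vicinal diol 17 (not isolated)
Conditions: OsO4 (2 mol%), NaIO4 (4 equiv), 2,6-lutidine (2 equiv), dioxane/H2O (3:1), rt
Reagents that add atoms: OsO4, O=[Os](=O)(=O)=O (oxygen carrier); NaIO4, [Na+].[O-]I(=O)(=O)=O (terminal oxygen source)
Why: The Lemieux–Johnson oxidation (catalytic dihydroxylation then periodate cleavage, buffered by 2,6-lutidine) shortens the allyl group by one carbon to the aldehyde without ozone, which would endanger the electron-rich arenes, and without acid, which would ionise the carbinol.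

Step 11
Reactants: 18 the (3R)-aldehyde carbinol (both C1 epimers)
Product: 21 (1S,2R,3R)-7-(TBS-oxy)-1-[4-(TBS-oxy)-3-methoxyphenyl]-3-[(TBDPS-oxy)methyl]-6-methoxy-1,2,3,4-tetrahydronaphthalene-2-carbaldehyde, via enamine cation 19 (not isolated), via ring-closed iminium 20 (not isolated)
Conditions: (2R,5R)-5-benzyl-2-tert-butyl-3-methylimidazolidin-4-one·CF3CO2H (20 mol%), CH2Cl2 (0.02 M), 0 °C to rt; Et3N quench
Reagents that add atoms: none
Why: The secondary amine condenses with the aldehyde of 18 to an E-enamine while the trifluoroacetic acid of the salt ionises the C1 carbinol, so both C1 epimers give the same planar diarylmethyl cation in 19 (equally drawn as an O-silylated para-quinone methide of the pendant ring, and also stabilised by the para C6 methoxy group of ring A); the enamine carbon C2 then bonds to C1, and hydrolysis of iminium 20 releases 21 and the catalyst. The closest known reaction is the organocatalytic SN1-type α-alkylation of aldehydes with diarylmethanols by enamine capture of a stabilised carbocation, used here in intramolecular form. Ring B closes in a 6-(enolexo)-exo-trig mode, since the enamine C=C and the C1=C(aryl) bond of the quinone-methide form both lie outside the new ring. C1 (S) is set under kinetic control by a chair-like transition state in which the bulky CH2OTBDPS arm on the fixed (R)-C3 centre and the pendant aryl group are equatorial and the C1 hydrogen, not the aryl group, points at the C4 methylene. C2 (R) results from bond formation on the Re face of the enamine carbon, which keeps the iminium carbon equatorial in that chair and is also the face left open by the benzyl group of the (2R,5R) catalyst (matched pair); should some 2,3-cis aldehyde form, base-mediated enolisation would move it to the all-equatorial trans,trans isomer. The step needs diastereoselection relative to C3 and ring closure in preference to intermolecular capture, which the equatorial C3 arm, high dilution, the lack of any β-hydrogen at C1 (no elimination) and the reversibility of cation capture by water should secure.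

Step 12
Reactants: 21 the tetralin-2-carbaldehyde
Product: 22 [(1S,2R,3R)-7-(TBS-oxy)-1-[4-(TBS-oxy)-3-methoxyphenyl]-3-[(TBDPS-oxy)methyl]-6-methoxy-1,2,3,4-tetrahydronaphthalen-2-yl]methanol
Conditions: NaBH4 (1.5 equiv), THF/MeOH (4:1), −20 to 0 °C
Reagents that add atoms: none
Why: Borohydride reduction of the aldehyde fixes the epimerisable C2 centre and unveils the one free primary hydroxyl, cold and briefly so that neither the aryl silyl ethers nor the position of the TBDPS group are disturbed.

Step 13
Reactants: 23 p-coumaric acid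
Product: 25 (E)-3-[4-(tert-butyldimethylsilyloxy)phenyl]prop-2-enoic acid, via silyl ester silyl ether 24 (not isolated)
Conditions: TBSCl (2.5 equiv), imidazole (5 equiv), DMF, rt; then AcOH/THF/H2O (3:1:1), rt
Reagents that add atoms: TBSCl, CC(C)(C)[Si](C)(C)Cl
Why: Exhaustive silylation followed by selective hydrolysis of the far more labile silyl ester in aqueous acetic acid leaves the phenol-protected acid with its E alkene untouched.

Step 14
Reactants: 22 the tetralin-2-methanol, 25 (E)-3-[4-(TBS-oxy)phenyl]prop-2-enoic acid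
Product: 26 [(1S,2R,3R)-7-(TBS-oxy)-1-[4-(TBS-oxy)-3-methoxyphenyl]-3-[(TBDPS-oxy)methyl]-6-methoxy-1,2,3,4-tetrahydronaphthalen-2-yl]methyl (E)-3-[4-(TBS-oxy)phenyl]prop-2-enoate
Conditions: N,N′-diisopropylcarbodiimide (1.5 equiv), 4-(dimethylamino)pyridine (DMAP, 0.2 equiv), CH2Cl2, 0 °C to rt
Reagents that add atoms: none
Why: Steglich esterification (carbodiimide activation with nucleophilic catalysis by DMAP) acylates the only free hydroxyl, so the coumaroyl group lands on the C2 arm with no regiochemical question.

Step 15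
Reactants: 26 the fully silylated ester
Product: 27 [(1S,2R,3R)-7-hydroxy-1-(4-hydroxy-3-methoxyphenyl)-3-(hydroxymethyl)-6-methoxy-1,2,3,4-tetrahydronaphthalen-2-yl]methyl (E)-3-(4-hydroxyphenyl)prop-2-enoate (target)
Conditions: HF·pyridine (excess), pyridine, THF, 0 °C to rt
Reagents that add atoms: none
Why: Fluoride-driven cleavage of the three aryl TBS ethers and the primary TBDPS ether under buffered, non-basic conditions should release the target without acyl migration to the neighbouring C3 hydroxymethyl group, conjugate addition or E/Z erosion of the coumarate.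

**Compound list**

1 | 6-bromovanillin | COc1cc(C=O)c(Br)cc1O | starting material
2 | 2-bromo-4-(TBS-oxy)-5-methoxybenzaldehyde | COc1cc(C=O)c(Br)cc1O[Si](C)(C)C(C)(C)C | intermediate
3 | [2-bromo-4-(TBS-oxy)-5-methoxyphenyl]methanol | COc1cc(CO)c(Br)cc1O[Si](C)(C)C(C)(C)C | intermediate
4 | 2-bromo-4-(TBS-oxy)-5-methoxybenzyl bromide | COc1cc(CBr)c(Br)cc1O[Si](C)(C)C(C)(C)C | intermediate
5 | (R)-4-benzyloxazolidin-2-one | O=C1N[C@H](Cc2ccccc2)CO1 | starting material
6 | pent-4-enoyl chloride | C=CCCC(=O)Cl | starting material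
7 | lithium (R)-4-benzyl-2-oxooxazolidin-3-ide | [Li+].O=C1[N-][C@H](Cc2ccccc2)CO1 | intermediate (not isolated)
8 | (R)-4-benzyl-3-(pent-4-enoyl)oxazolidin-2-one | C=CCCC(=O)N1[C@H](Cc2ccccc2)COC1=O | intermediate
9 | sodium Z-enolate of 8 | [Na+].C=CC/C=C(\[O-])N1[C@H](Cc2ccccc2)COC1=O | intermediate (not isolated)
10 | (R)-4-benzyl-3-[(2S)-2-[[2-bromo-4-(TBS-oxy)-5-methoxyphenyl]methyl]pent-4-enoyl]oxazolidin-2-one | C=CC[C@@H](Cc1cc(OC)c(O[Si](C)(C)C(C)(C)C)cc1Br)C(=O)N1[C@H](Cc2ccccc2)COC1=O | intermediate
11 | (2S)-2-[[2-bromo-4-(TBS-oxy)-5-methoxyphenyl]methyl]pent-4-en-1-ol | C=CC[C@@H](Cc1cc(OC)c(O[Si](C)(C)C(C)(C)C)cc1Br)CO | intermediate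
12 | TBDPS ether of 11 | C=CC[C@@H](Cc1cc(OC)c(O[Si](C)(C)C(C)(C)C)cc1Br)CO[Si](c1ccccc1)(c1ccccc1)C(C)(C)C | intermediate
13 | vanillin | COc1cc(C=O)ccc1O | starting material
14 | 4-(TBS-oxy)-3-methoxybenzaldehyde | COc1cc(C=O)ccc1O[Si](C)(C)C(C)(C)C | intermediate
15 | aryllithium from 12 (Li in place of Br) | C=CC[C@@H](Cc1cc(OC)c(O[Si](C)(C)C(C)(C)C)cc1[Li])CO[Si](c1ccccc1)(c1ccccc1)C(C)(C)C | intermediate (not isolated)
16 | diaryl carbinol with (2S)-pentenyl chain, both C1 epimers | COc1cc(C(O)c2cc(O[Si](C)(C)C(C)(C)C)c(OC)cc2C[C@@H](CO[Si](c3ccccc3)(c3ccccc3)C(C)(C)C)CC=C)ccc1O[Si](C)(C)C(C)(C)C | intermediate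
17 | vicinal diol from 16 (terminal alkene dihydroxylated) | COc1cc(C(O)c2cc(O[Si](C)(C)C(C)(C)C)c(OC)cc2C[C@@H](CO[Si](c3ccccc3)(c3ccccc3)C(C)(C)C)CC(O)CO)ccc1O[Si](C)(C)C(C)(C)C | intermediate (not isolated)
18 | (3R)-aldehyde with C1 diaryl carbinol, both C1 epimers (key-step precursor) | COc1cc(C(O)c2cc(O[Si](C)(C)C(C)(C)C)c(OC)cc2C[C@@H](CO[Si](c3ccccc3)(c3ccccc3)C(C)(C)C)CC=O)ccc1O[Si](C)(C)C(C)(C)C | intermediate
19 | E-enamine of 18 with the (2R,5R)-imidazolidinone, C1 as diarylmethyl cation, trifluoroacetate | COc1cc([CH+]c2cc(O[Si](C)(C)C(C)(C)C)c(OC)cc2C[C@@H](CO[Si](c3ccccc3)(c3ccccc3)C(C)(C)C)/C=C/N3[C@@H](C(C)(C)C)N(C)C(=O)[C@H]3Cc3ccccc3)ccc1O[Si](C)(C)C(C)(C)C.[O-]C(=O)C(F)(F)F | intermediate (not isolated)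
20 | ring-closed iminium trifluoroacetate of 21 with the catalyst | COc1cc([C@H]2c3cc(O[Si](C)(C)C(C)(C)C)c(OC)cc3C[C@@H](CO[Si](c4ccccc4)(c4ccccc4)C(C)(C)C)[C@@H]2C=[N+]2[C@@H](C(C)(C)C)N(C)C(=O)[C@H]2Cc2ccccc2)ccc1O[Si](C)(C)C(C)(C)C.[O-]C(=O)C(F)(F)F | intermediate (not isolated)
21 | (1S,2R,3R)-1-aryltetralin-2-carbaldehyde, trans,trans (key-step product) | COc1cc([C@H]2c3cc(O[Si](C)(C)C(C)(C)C)c(OC)cc3C[C@@H](CO[Si](c4ccccc4)(c4ccccc4)C(C)(C)C)[C@@H]2C=O)ccc1O[Si](C)(C)C(C)(C)C | intermediate
22 | (1S,2R,3R)-tetralin-2-methanol | COc1cc([C@H]2c3cc(O[Si](C)(C)C(C)(C)C)c(OC)cc3C[C@@H](CO[Si](c4ccccc4)(c4ccccc4)C(C)(C)C)[C@@H]2CO)ccc1O[Si](C)(C)C(C)(C)C | intermediate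
23 | p-coumaric acid | O=C(O)/C=C/c1ccc(O)cc1 | starting material
24 | tert-butyldimethylsilyl (E)-3-[4-(TBS-oxy)phenyl]prop-2-enoate | CC(C)(C)[Si](C)(C)OC(=O)/C=C/c1ccc(O[Si](C)(C)C(C)(C)C)cc1 | intermediate (not isolated)
25 | (E)-3-[4-(TBS-oxy)phenyl]prop-2-enoic acid | O=C(O)/C=C/c1ccc(O[Si](C)(C)C(C)(C)C)cc1 | intermediate
26 | fully silylated coumarate ester | COc1cc([C@H]2c3cc(O[Si](C)(C)C(C)(C)C)c(OC)cc3C[C@@H](CO[Si](c4ccccc4)(c4ccccc4)C(C)(C)C)[C@@H]2COC(=O)/C=C/c2ccc(O[Si](C)(C)C(C)(C)C)cc2)ccc1O[Si](C)(C)C(C)(C)C | intermediate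
27 | CNP0403384.1, (1S,2R,3R) | COc1cc([C@H]2c3cc(O)c(OC)cc3C[C@@H](CO)[C@@H]2COC(=O)/C=C/c2ccc(O)cc2)ccc1O | target

**Step count.** Total: 15 steps. Longest linear sequence: 12 steps (1, 2, 3, 5, 6, 7, 9, 10, 11, 12, 14, 15), from 6-bromovanillin.

**Steps most likely to fail**

Step 11. The carbinol may ionise too slowly under the weak acid of the catalyst salt, the cation may be drained by intermolecular capture or by loss of the pendant aryl silyl group, and facial control at C1 may erode if the catalyst and the chair preference disagree. Fallback, setting out from 18: silylation with Me3SiOTf/Et3N (CH2Cl2, 0 °C) would give the bis(trimethylsilyl) compound F1, which is the enol silane of the aldehyde with the C1 carbinol as its trimethylsilyl ether. Catalytic Me3SiOTf (or BF3·OEt2) in CH2Cl2 at −78 °C would then ionise the C1 silyl ether, and the enol silane would capture the cation in a Lewis-acid-mediated Mukaiyama-type SN1 alkylation. This forms the same bond through the same chair under substrate control alone, with DBU equilibration at C2 if required. The route is rejoined at aldehyde 21.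

Step 15. Cleavage of the aryl silyl ethers by HF·pyridine may stall, and more forcing or basic fluoride conditions could bring migration of the coumaroyl group to the C3 arm or damage to the enoate. Fallback, setting out from alcohol 22: heating with Meldrum's acid (toluene, 100 °C) would give the malonic half ester F2. All four silyl groups would then be removed with Bu4NF/AcOH or HF·pyridine, now with no cinnamate in the molecule, to give the desilylated half ester F3. Knoevenagel–Doebner condensation of F3 with 4-hydroxybenzaldehyde (pyridine, catalytic piperidine, 60 °C; decarboxylative and E-selective) would build the coumarate last and arrive at target 27, bypassing 25 and 26.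

Step 9. Bromine–lithium exchange may be incomplete, or the aryllithium may be quenched or butylated before it adds to the aldehyde. Fallback, setting out from bromide 12: Miyaura borylation (B2pin2, Pd(dppf)Cl2, KOAc, dioxane, 85 °C) would give the pinacol boronate F4. Rhodium-catalysed 1,2-addition of F4 to aldehyde 14 ([Rh(OH)(cod)]2, dioxane/H2O, 60 °C) would then deliver carbinol 16, where the route is rejoined.

**Further compounds**

F1 | step 11 | trimethylsilyl enol ether of 18 with the C1 carbinol as trimethylsilyl ether (E/Z and C1 mixture) | COc1cc(C(O[Si](C)(C)C)c2cc(O[Si](C)(C)C(C)(C)C)c(OC)cc2C[C@@H](CO[Si](c3ccccc3)(c3ccccc3)C(C)(C)C)C=CO[Si](C)(C)C)ccc1O[Si](C)(C)C(C)(C)C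
F2 | step 15 | malonic half ester of alcohol 22 | COc1cc([C@H]2c3cc(O[Si](C)(C)C(C)(C)C)c(OC)cc3C[C@@H](CO[Si](c4ccccc4)(c4ccccc4)C(C)(C)C)[C@@H]2COC(=O)CC(=O)O)ccc1O[Si](C)(C)C(C)(C)C
F3 | step 15 | fully desilylated malonic half ester | COc1cc([C@H]2c3cc(O)c(OC)cc3C[C@@H](CO)[C@@H]2COC(=O)CC(=O)O)ccc1O
F4 | step 9 | pinacol boronate from 12 (Bpin in place of Br) | C=CC[C@@H](Cc1cc(OC)c(O[Si](C)(C)C(C)(C)C)cc1B1OC(C)(C)C(C)(C)O1)CO[Si](c1ccccc1)(c1ccccc1)C(C)(C)C
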